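In a closed, stirred vessel of constant volume the starting material heads a reversible chain of isomers, while the protic impurity can remove it by a step with no way back.

| flask | starting material | protic impurity | temperature | remark | time |
|---|---|---|---|---|---|
| epsilon | 0.20 M | 0.090 M | 30 °C | run made earlier |  |
| alpha | 0.45 M | 0.090 M | 52 °C | run made earlier |  |
| ochre | 0.30 M | 0.0900 M |  | at 60 °C throughout | 40 min |
| blue | 0.30 M | 0.0900 M |  | at 20 °C until 40 min, from then on at 60 °C | 80 min |

- epsilon (time / min: target / %, starting material / %): 12.0: 14.0, 7.6; 25.0: 11.4, 5.1; 40.0: 11.1, 5.8; 50.0: 10.8, 5.9; 60.0: 11.5, 5.5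
- alpha (time / min: target / %, starting material / %): 4.00: 21.7, 22.1; 8.00: 21.6, 22.7; 12.0: 22.8, 23.2; 15.0: 21.5, 23.1; 20.0: 21.4, 22.3

(scatter of a reading: 0.5 percentage points)

1. which of the two ends with the higher amount of target, in percent of the starting material charged ("neither" if they lie within 2 percentage points) (ochre / blue / neither)
2. target at the end, in percent of the starting material charged, ochre
3. target at the end, in percent of the starting material charged, blue

- the numbers in the tables scatter with a standard deviation of 0.5 percentage points
- candidate steps: starting material <-> target; target <-> isomer of the product A; isomer of the product A <-> isomer of the product B; target <-> isomer of the product C; starting material + protic impurity -> quenched substrate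

What can we freeze? In ochre and blue the protic impurity is the limiting reagent, since c(protic impurity) is below c(starting material), and we assume it is used up, one for one. That leaves 70.0% of the charge, one minus the ratio c(protic impurity)/c(starting material), to the reversible chain: the pool.

Now the ladder of times, fastest first. Alpha at 52 °C reads level from 4.00 min on. Epsilon at 30 °C falls from 14.0% target at 12.0 min to 11.4% at 25.0 min, then stays. On the last rung the readings are flat, and we reckon each run's pool the same way: as read, target holds 20.4% of its pool in epsilon and 27.2% in alpha.

Ochre's 40 min at 60 °C is far longer than alpha's 4.00 min, and blue has 40.0 min hot after its cold spell. So we commit to about alpha's share of the pool in both flasks, which comes to 19.1% of the starting material charged.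

The forecast, a little higher than ours, says neither, with 19.4% (17.8% to 21%) for ochre and 19.4% (17.6% to 21.2%) for blue: “Blue's cold period only delays things”.

The flasks give 20.6% in ochre and 20.6% in blue, so neither.

    starting material ⇌ target (K = 2.34, k = 0.0937 min⁻¹, Ea = 88.0 kJ mol⁻¹, ΔH = −22.0 kJ mol⁻¹)
    target ⇌ isomer of the product A (K = 1.03, k = 0.113 min⁻¹, Ea = 83.0 kJ mol⁻¹, ΔH = −51.0 kJ mol⁻¹)
    isomer of the product A ⇌ isomer of the product B (K = 0.540, k = 0.221 min⁻¹, Ea = 79.0 kJ mol⁻¹, ΔH = −12.0 kJ mol⁻¹)
    target ⇌ isomer of the product C (K = 5.80, k = 0.118 min⁻¹, Ea = 77.0 kJ mol⁻¹, ΔH = −35.0 kJ mol⁻¹)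
    starting material + protic impurity → quenched substrate (k = 0.548 M⁻¹ min⁻¹, Ea = 69.0 kJ mol⁻¹)
    (constants at 20 °C)

At the end of blue the slowest mode has a half-life of 0.543 min, far shorter than the 40.0 min of heating. Quenched substrate then stands at 30.0% and protic impurity at 0%, and target holds 29.4% of the pool.

A neighbour flask changes the charge: with 0.36 M of protic impurity in blue's recipe, the pool reckons to −20.0%, so by this reckoning starting material is the limiting reagent and 16.7% of the impurity is surplus. That flask gives 0% target, with 17% of the impurity left.

The readings are simulated with constants of no real substance.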